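The target is cut at C2–C3 of the dihydropyran ring. C2 is fully substituted (O1, CH3, C3, C1') and lies between an arylethyl half and a C18 branched-chain half, so a stereospecific 1,2-metallate shift can join both halves and create the quaternary stereocentre in one operation: the α-lithiated (R)-secondary 2,4,6-triisopropylbenzoate of the chain captures an arylethyl boronic ester, and the C3 methylene moves from boron to C2 as benzoate leaves. The precursor benzoate 24 is assembled from chiral-pool pieces by two copper-catalysed alkyl–alkyl couplings and an epoxide opening; the boron partner 7 is a hydroquinone dimethyl ether. Oxidation of C–B, quinone formation and reductive closure of C8a–O1 complete the chromanol.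

Key step: step 13

Remark: boron is carried as the neopentyl glycol ester in 7 and 27, because a hindered tertiary α-oxy organolithium captures this less encumbered ester much more readily than a pinacol ester; the carbon skeletons and the bond formed are unchanged.
Remark: 4, 8, 14, 16 and (S)-propylene oxide are taken as commercial; the (R)-benzoate is reached by Mitsunobu inversion of the (S)-carbinol.

Step 1
Reactants: 1 trimethylhydroquinone (2,3,5-trimethylbenzene-1,4-diol)
Product: 2 1,4-dimethoxy-2,3,5-trimethylbenzene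
Conditions: MeI, K2CO3, DMF, 40 °C, N2
Reagents that add atoms: iodomethane, CI
Why: Williamson O-methylation of both phenols under mild base with exclusion of air should give the bis-ether cleanly; no stereocentre is involved.

Step 2
Reactants: 2 1,4-dimethoxy-2,3,5-trimethylbenzene
Product: 3 1-bromo-2,5-dimethoxy-3,4,6-trimethylbenzene
Conditions: N-bromosuccinimide, MeCN, 0 °C → rt, dark
Reagents that add atoms: N-bromosuccinimide, O=C1CCC(=O)N1Br
Why: Electrophilic aromatic bromination can only occur at the single unsubstituted position of the electron-rich ring.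

Step 3
Reactants: 3 1-bromo-2,5-dimethoxy-3,4,6-trimethylbenzene; 4 4,4,5,5-tetramethyl-2-vinyl-1,3,2-dioxaborolane
Product: 5 1-ethenyl-2,5-dimethoxy-3,4,6-trimethylbenzene
Conditions: Pd(OAc)2 (3 mol%), SPhos (6 mol%), K3PO4, toluene/H2O, 90 °C
Reagents that add atoms: none
Why: Suzuki–Miyaura coupling with a bulky biarylphosphine ligand suits di-ortho-substituted electron-rich aryl bromides and should install the two carbons that become C4 and C3.

Step 4
Reactants: 5 1-ethenyl-2,5-dimethoxy-3,4,6-trimethylbenzene
Product: 7 2-[2-(2,5-dimethoxy-3,4,6-trimethylphenyl)ethyl]-5,5-dimethyl-1,3,2-dioxaborinane, via catechol boronate 6 (not isolated)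
Conditions: catecholborane (2 equiv), neat, 90 °C; then neopentyl glycol, THF, rt
Reagents that add atoms: catecholborane, [H]B1Oc2ccccc2O1; 2,2-dimethylpropane-1,3-diol, OCC(C)(C)CO
Why: Thermal anti-Markovnikov hydroboration should place boron on the terminal carbon because the di-ortho-substituted ring shields the benzylic carbon and is twisted out of conjugation, and the labile catechol ester then exchanges for the aliphatic diol (transesterification).

Step 5
Reactants: 8 (3R)-5-methoxy-3-methyl-5-oxopentanoic acid (methyl (R)-3-methylglutarate half-ester)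
Product: 10 (4S)-4-methyloxan-2-one, via hydroxy acid 9 (not isolated)
Conditions: NaH (1.0 equiv), THF, 0 °C; LiBH4, 0 °C → rt; then 2 M HCl
Reagents that add atoms: none
Why: Chemoselective borohydride reduction, in which LiBH4 reduces the methyl ester but not the carboxylate salt, followed by acid lactonisation should differentiate the two chain ends without touching the C3 stereocentre.

Step 6
Reactants: 10 (4S)-4-methyloxan-2-one
Product: 12 (3R)-5-chloro-3-methylpentan-1-ol, via acyl chloride 11 (not isolated)
Conditions: SOCl2, ZnCl2 (cat.), 60 °C; evaporate; LiBH4, THF, 0 °C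
Reagents that add atoms: thionyl chloride, O=S(Cl)Cl
Why: ZnCl2-assisted ring-opening chlorination of the lactone (chloride SN2 at the O–CH2 carbon) should give the ω-chloro acyl chloride, of which only the acyl chloride is reduced by borohydride; the stereocentre is remote from both events.

Step 7
Reactants: 12 (3R)-5-chloro-3-methylpentan-1-ol
Product: 13 (3R)-5-chloro-3-methylpentyl 4-methylbenzenesulfonate
Conditions: TsCl, pyridine, CH2Cl2, 0 °C
Reagents that add atoms: 4-methylbenzenesulfonyl chloride, Cc1ccc(cc1)S(=O)(=O)Cl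
Why: Sulfonylation of the primary alcohol gives a leaving group far more reactive than the primary chloride in copper-catalysed coupling.

Step 8
Reactants: 14 (2S)-3-bromo-2-methylpropan-1-ol
Product: 15 (2S)-1-bromo-3-chloro-2-methylpropane
Conditions: PPh3, N-chlorosuccinimide, CH2Cl2, 0 °C → rt
Reagents that add atoms: N-chlorosuccinimide, O=C1CCC(=O)N1Cl
Why: Appel-type chlorination replaces OH by Cl under neutral conditions without free halide that could exchange the bromide, so the two ends stay distinct and the configuration, which depends only on which end carries which halogen, is kept.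

Step 9
Reactants: 16 4-bromo-2-methylbut-1-ene; 15 (2S)-1-bromo-3-chloro-2-methylpropane
Product: 18 (6R)-7-chloro-2,6-dimethylhept-1-ene, via Grignard reagent 17 (not isolated)
Conditions: 16, Mg, THF; then 15, Li2CuCl4 (3 mol%), NMP, THF, 0 °C → rt
Reagents that add atoms: none
Why: Copper-catalysed sp3–sp3 Grignard cross-coupling reacts at C–Br and leaves C–Cl, forming C9'–C10' and carrying the C8' stereocentre unchanged from 14.

Step 10
Reactants: 18 (6R)-7-chloro-2,6-dimethylhept-1-ene; 13 (3R)-5-chloro-3-methylpentyl 4-methylbenzenesulfonate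
Product: 20 (6S,10R)-12-chloro-2,6,10-trimethyldodec-1-ene, via Grignard reagent 19 (not isolated)
Conditions: 18, Mg, THF, reflux; then 13, Li2CuCl4 (3 mol%), THF, −20 °C → rt
Reagents that add atoms: none
Why: The same copper-catalysed alkyl–alkyl cross-coupling should displace the unbranched primary tosylate selectively over the chloride, forming C6'–C7' and uniting the C8' and C4' stereocentres, neither of which is at a reacting carbon.

Step 11
Reactants: 20 (6S,10R)-12-chloro-2,6,10-trimethyldodec-1-ene; 21 (S)-propylene oxide ((2S)-2-methyloxirane)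
Product: 23 (2S,6R,10S)-6,10,14-trimethylpentadec-14-en-2-ol, via Grignard reagent 22 (not isolated)
Conditions: 20, Mg, THF, reflux; CuI (10 mol%), 21, −30 → 0 °C; aq. NH4Cl
Reagents that add atoms: none
Why: Copper-catalysed epoxide opening by the Grignard reagent occurs at the unsubstituted CH2, so the C–O bond of the stereocentre is untouched and the carbinol has the configuration of the (S)-epoxide.

Step 12
Reactants: 23 (2S,6R,10S)-6,10,14-trimethylpentadec-14-en-2-ol
Product: 24 (2R,6R,10S)-6,10,14-trimethylpentadec-14-en-2-yl 2,4,6-tri(propan-2-yl)benzoate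
Conditions: 2,4,6-triisopropylbenzoic acid, PPh3, DIAD, THF, 0 °C → rt
Reagents that add atoms: 2,4,6-tri(propan-2-yl)benzoic acid, CC(C)c1cc(C(C)C)c(C(=O)O)c(C(C)C)c1
Why: Mitsunobu esterification with the hindered but acidic carboxylic acid proceeds by SN2 at the carbinol carbon, inverting (S) to the (R)-ester required.

Step 13
Reactants: 24 (2R,6R,10S)-6,10,14-trimethylpentadec-14-en-2-yl 2,4,6-tri(propan-2-yl)benzoate; 7 2-[2-(2,5-dimethoxy-3,4,6-trimethylphenyl)ethyl]-5,5-dimethyl-1,3,2-dioxaborinane
Product: 27 2-[(3S,7R,11S)-1-(2,5-dimethoxy-3,4,6-trimethylphenyl)-3,7,11,15-tetramethylhexadec-15-en-3-yl]-5,5-dimethyl-1,3,2-dioxaborinane, via lithiated benzoate 25 (not isolated), via boronate complex 26 (not isolated)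
Conditions: sBuLi (1.6 equiv), TMEDA (6 equiv), cyclopentyl methyl ether, −60 °C; 7 (2 equiv), −60 °C; then 50 °C
Reagents that add atoms: none
Why: The benzoate carbonyl directs sBuLi/TMEDA to the C2–H of 24, and the resulting tertiary α-oxy organolithium 25 is configurationally stable at −60 °C and is captured at boron of 7 with retention to give boronate complex 26. On warming, the C3 methylene migrates from boron to C2 anti-periplanar to the departing triisopropylbenzoate (invertive 1,2-metallate rearrangement), forming the C2–C3 bond. This is the known lithiation–borylation of enantioenriched secondary dialkyl triisopropylbenzoates with neopentyl glycol boronic esters, a Matteson-type homologation. No ring is closed. The new fully substituted stereocentre is controlled by the substrate alone, since retention in lithiation and borylation followed by inversion in the shift converts the (R)-carbinol centre into the (S)-boronate that corresponds to (R)-C2 of the target. The step needs stereospecificity and chemoselectivity, which should be secured by the low temperature (no racemisation of 25, no allylic metallation of the isopropenyl group), by the unhindered primary migrating group and the small diol on boron (fast complexation, a single migrating carbon), and by adding the methoxyarene partner only after the base has reacted with 24, any excess being scavenged at boron.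

Step 14
Reactants: 27 2-[(3S,7R,11S)-1-(2,5-dimethoxy-3,4,6-trimethylphenyl)-3,7,11,15-tetramethylhexadec-15-en-3-yl]-5,5-dimethyl-1,3,2-dioxaborinane
Product: 28 (3R,7R,11S)-1-(2,5-dimethoxy-3,4,6-trimethylphenyl)-3,7,11,15-tetramethylhexadec-15-en-3-ol
Conditions: 30% H2O2, 2 M NaOH, THF, 0 °C → rt
Reagents that add atoms: hydrogen peroxide, OO
Why: Alkaline peroxide oxidation of the C–B bond moves C2 from boron to oxygen with retention (the descriptor change is formal), and the isolated alkene is inert to hydroperoxide anion.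

Step 15
Reactants: 28 (3R,7R,11S)-1-(2,5-dimethoxy-3,4,6-trimethylphenyl)-3,7,11,15-tetramethylhexadec-15-en-3-ol
Product: 29 2-[(3R,7R,11S)-3-hydroxy-3,7,11,15-tetramethylhexadec-15-en-1-yl]-3,5,6-trimethylcyclohexa-2,5-diene-1,4-dione
Conditions: (NH4)2Ce(NO3)6 (2.5 equiv), MeCN/H2O, 0 °C
Reagents that add atoms: water, O
Why: Oxidative demethylation of the para-dimethoxyarene by tetravalent cerium (single-electron oxidation, then water attack at the two ipso carbons) should give the quinone at 0 °C before the alkene or the tertiary alcohol can react.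

Step 16
Reactants: 29 2-[(3R,7R,11S)-3-hydroxy-3,7,11,15-tetramethylhexadec-15-en-1-yl]-3,5,6-trimethylcyclohexa-2,5-diene-1,4-dione
Product: 31 (2R)-2,5,7,8-tetramethyl-2-[(4R,8S)-4,8,12-trimethyltridec-12-en-1-yl]-3,4-dihydro-2H-chromen-6-ol (CNP0115007.1), via hydroquinone 30 (not isolated)
Conditions: Na2S2O4, THF/H2O, rt; then p-TsOH·H2O (cat.), toluene, 40 °C, argon
Reagents that add atoms: none
Why: Dithionite reduction and mild acid should effect the classical chromanol cyclodehydration, in which the tertiary hydroxyl adds to C8a of the keto tautomer (cyclic hemiketal) and the former phenolic oxygen leaves as water, so C2–O1 is never broken and C2 keeps its configuration.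

Compound list
1 | trimethylhydroquinone (2,3,5-trimethylbenzene-1,4-diol) | Cc1cc(O)c(C)c(C)c1O | starting material
2 | 1,4-dimethoxy-2,3,5-trimethylbenzene | COc1cc(C)c(OC)c(C)c1C | intermediate
3 | 1-bromo-2,5-dimethoxy-3,4,6-trimethylbenzene | COc1c(C)c(C)c(OC)c(C)c1Br | intermediate
4 | 4,4,5,5-tetramethyl-2-vinyl-1,3,2-dioxaborolane | C=CB1OC(C)(C)C(C)(C)O1 | starting material
5 | 1-ethenyl-2,5-dimethoxy-3,4,6-trimethylbenzene | COc1c(C)c(C)c(OC)c(C)c1C=C | intermediate
6 | 2-[2-(2,5-dimethoxy-3,4,6-trimethylphenyl)ethyl]-1,3,2-benzodioxaborole (formed in the flask) | COc1c(C)c(C)c(OC)c(C)c1CCB1Oc2ccccc2O1 | intermediate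
7 | 2-[2-(2,5-dimethoxy-3,4,6-trimethylphenyl)ethyl]-5,5-dimethyl-1,3,2-dioxaborinane | COc1c(C)c(C)c(OC)c(C)c1CCB1OCC(C)(C)CO1 | intermediate
8 | (3R)-5-methoxy-3-methyl-5-oxopentanoic acid | OC(=O)C[C@@H](C)CC(=O)OC | starting material
9 | (3S)-5-hydroxy-3-methylpentanoic acid (carboxylate salt in the flask) | OC(=O)C[C@@H](C)CCO | intermediate
10 | (4S)-4-methyloxan-2-one | O=C1C[C@@H](C)CCO1 | intermediate
11 | (3S)-5-chloro-3-methylpentanoyl chloride (formed in the flask) | ClC(=O)C[C@@H](C)CCCl | intermediate
12 | (3R)-5-chloro-3-methylpentan-1-ol | OCC[C@@H](C)CCCl | intermediate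
13 | (3R)-5-chloro-3-methylpentyl 4-methylbenzenesulfonate | Cc1ccc(cc1)S(=O)(=O)OCC[C@@H](C)CCCl | intermediate
14 | (2S)-3-bromo-2-methylpropan-1-ol | BrC[C@@H](C)CO | starting material
15 | (2S)-1-bromo-3-chloro-2-methylpropane | BrC[C@@H](C)CCl | intermediate
16 | 4-bromo-2-methylbut-1-ene | C=C(C)CCBr | starting material
17 | (3-methylbut-3-en-1-yl)magnesium bromide (formed in the flask) | C=C(C)CC[Mg]Br | intermediate
18 | (6R)-7-chloro-2,6-dimethylhept-1-ene | C=C(C)CCC[C@@H](C)CCl | intermediate
19 | [(2R)-2,6-dimethylhept-6-en-1-yl]magnesium chloride (formed in the flask) | C=C(C)CCC[C@@H](C)C[Mg]Cl | intermediate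
20 | (6S,10R)-12-chloro-2,6,10-trimethyldodec-1-ene | C=C(C)CCC[C@@H](C)CCC[C@@H](C)CCCl | intermediate
21 | (S)-propylene oxide ((2S)-2-methyloxirane) | C[C@H]1CO1 | starting material
22 | [(3R,7S)-3,7,11-trimethyldodec-11-en-1-yl]magnesium chloride (formed in the flask) | C=C(C)CCC[C@@H](C)CCC[C@@H](C)CC[Mg]Cl | intermediate
23 | (2S,6R,10S)-6,10,14-trimethylpentadec-14-en-2-ol | C=C(C)CCC[C@@H](C)CCC[C@@H](C)CCC[C@H](C)O | intermediate
24 | (2R,6R,10S)-6,10,14-trimethylpentadec-14-en-2-yl 2,4,6-tri(propan-2-yl)benzoate | C=C(C)CCC[C@@H](C)CCC[C@@H](C)CCC[C@@H](C)OC(=O)c1c(C(C)C)cc(C(C)C)cc1C(C)C | intermediate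
25 | (2R,6R,10S)-2-lithio-6,10,14-trimethylpentadec-14-en-2-yl 2,4,6-tri(propan-2-yl)benzoate (formed in the flask) | C=C(C)CCC[C@@H](C)CCC[C@@H](C)CCC[C@@]([Li])(C)OC(=O)c1c(C(C)C)cc(C(C)C)cc1C(C)C | intermediate
26 | lithium [2-(2,5-dimethoxy-3,4,6-trimethylphenyl)ethyl](2,2-dimethylpropane-1,3-diolato){(2R,6R,10S)-6,10,14-trimethyl-2-[2,4,6-tri(propan-2-yl)benzoyloxy]pentadec-14-en-2-yl}borate (formed in the flask) | C=C(C)CCC[C@@H](C)CCC[C@@H](C)CCC[C@@](C)(OC(=O)c1c(C(C)C)cc(C(C)C)cc1C(C)C)[B-]1(CCc2c(C)c(OC)c(C)c(C)c2OC)OCC(C)(C)CO1.[Li+] | intermediate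
27 | 2-[(3S,7R,11S)-1-(2,5-dimethoxy-3,4,6-trimethylphenyl)-3,7,11,15-tetramethylhexadec-15-en-3-yl]-5,5-dimethyl-1,3,2-dioxaborinane | C=C(C)CCC[C@@H](C)CCC[C@@H](C)CCC[C@@](C)(B1OCC(C)(C)CO1)CCc1c(C)c(OC)c(C)c(C)c1OC | intermediate
28 | (3R,7R,11S)-1-(2,5-dimethoxy-3,4,6-trimethylphenyl)-3,7,11,15-tetramethylhexadec-15-en-3-ol | C=C(C)CCC[C@@H](C)CCC[C@@H](C)CCC[C@@](C)(O)CCc1c(C)c(OC)c(C)c(C)c1OC | intermediate
29 | 2-[(3R,7R,11S)-3-hydroxy-3,7,11,15-tetramethylhexadec-15-en-1-yl]-3,5,6-trimethylcyclohexa-2,5-diene-1,4-dione | C=C(C)CCC[C@@H](C)CCC[C@@H](C)CCC[C@@](C)(O)CCC1=C(C)C(=O)C(C)=C(C)C1=O | intermediate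
30 | 2-[(3R,7R,11S)-3-hydroxy-3,7,11,15-tetramethylhexadec-15-en-1-yl]-3,5,6-trimethylbenzene-1,4-diol (formed in the flask) | C=C(C)CCC[C@@H](C)CCC[C@@H](C)CCC[C@@](C)(O)CCc1c(C)c(O)c(C)c(C)c1O | intermediate
31 | (2R)-2,5,7,8-tetramethyl-2-[(4R,8S)-4,8,12-trimethyltridec-12-en-1-yl]-3,4-dihydro-2H-chromen-6-ol | C=C(C)CCC[C@@H](C)CCC[C@@H](C)CCC[C@]1(C)CCc2c(C)c(O)c(C)c(C)c2O1 | target

Total step count: 16.
Longest linear sequence: 10 steps (8 → 10 → 12 → 13 → 20 → 23 → 24 → 27 → 28 → 29 → 31; steps 5, 6, 7, 10, 11, 12, 13, 14, 15, 16).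

Steps most likely to fail

1. Step 13. The risk is incomplete α-deprotonation of the hindered secondary benzoate, or slow and reversible capture of the tertiary organolithium at boron, which would return starting ester or erode stereochemical fidelity. The fallback sets out from arene 2 and Grignard reagent 22 (made from 20 as in step 11) and comes back at tertiary alcohol 28. Blanc chloromethylation of 2 ((CH2O)n, HCl, AcOH) should give 1-(chloromethyl)-2,5-dimethoxy-3,4,6-trimethylbenzene F1. With Mg in THF this gives (2,5-dimethoxy-3,4,6-trimethylbenzyl)magnesium chloride F2. With CuI catalysis F2 should open commercial (R)-2-methylglycidol, whose hydroxyl is first deprotonated with iPrMgCl, at the unsubstituted ring carbon to give (2S)-4-(2,5-dimethoxy-3,4,6-trimethylphenyl)-2-methylbutane-1,2-diol F3. Selective sulfonylation of the primary hydroxyl (TsCl, pyridine) gives (2S)-4-(2,5-dimethoxy-3,4,6-trimethylphenyl)-2-hydroxy-2-methylbutyl 4-methylbenzenesulfonate F4. K2CO3 in MeOH closes this to (2S)-2-[2-(2,5-dimethoxy-3,4,6-trimethylphenyl)ethyl]-2-methyloxirane F5. Grignard reagent 22 with CuI should then open F5 at its CH2 to give 28 directly. The C2–O bond is never broken in this sequence, so the configuration comes from the epoxy alcohol instead of from a boronate shift.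

2. Step 16. The risk is protonation of the 1,1-disubstituted alkene (double-bond migration or solvent addition), or ionisation of the tertiary carbinol, competing with ring closure under acid. The fallback sets out from quinone 29 and comes back at 31. Acid-catalysed ketal exchange (HC(OMe)3, MeOH, pyridinium p-toluenesulfonate, rt) should trap the C8a hemiketal as the cyclic methyl ketal (2R)-8a-methoxy-2,5,7,8-tetramethyl-2-[(4R,8S)-4,8,12-trimethyltridec-12-en-1-yl]-2,3,4,8a-tetrahydro-6H-chromen-6-one F6, as a mixture of C8a epimers. Zinc dust in AcOH/THF at rt (or ascorbic acid) should then reduce the ketal with loss of methanol to 31. Ring closure and reduction are thereby separated, the only acid in the reduction is acetic acid, and C2–O1 is already in place.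

3. Step 9. The risk is slow substitution at the β-branched C–Br bond, which lets Grignard homocoupling and halide exchange between the two ends compete; the exchange would erode enantiopurity. The fallback reverses the polarity, sets out from 14 and 16 and comes back at 18. Silylation of 14 (TBSCl, imidazole, DMF) gives [(2S)-3-bromo-2-methylpropoxy](tert-butyl)dimethylsilane F7. Mg in THF gives {(2S)-3-[tert-butyl(dimethyl)silyl]oxy-2-methylpropyl}magnesium bromide F8. Li2CuCl4-catalysed coupling of F8 with the unbranched primary bromide 16 should give tert-butyl{[(2R)-2,6-dimethylhept-6-en-1-yl]oxy}dimethylsilane F9. Bu4NF in THF frees (2R)-2,6-dimethylhept-6-en-1-ol F10. PPh3 and N-chlorosuccinimide then give 18.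

Further compounds
F1 | step 13 | 1-(chloromethyl)-2,5-dimethoxy-3,4,6-trimethylbenzene | COc1c(C)c(C)c(OC)c(C)c1CCl
F2 | step 13 | (2,5-dimethoxy-3,4,6-trimethylbenzyl)magnesium chloride | COc1c(C)c(C)c(OC)c(C)c1C[Mg]Cl
F3 | step 13 | (2S)-4-(2,5-dimethoxy-3,4,6-trimethylphenyl)-2-methylbutane-1,2-diol | OC[C@](O)(C)CCc1c(C)c(OC)c(C)c(C)c1OC
F4 | step 13 | (2S)-4-(2,5-dimethoxy-3,4,6-trimethylphenyl)-2-hydroxy-2-methylbutyl 4-methylbenzenesulfonate | Cc1ccc(cc1)S(=O)(=O)OC[C@](O)(C)CCc2c(C)c(OC)c(C)c(C)c2OC
F5 | step 13 | (2S)-2-[2-(2,5-dimethoxy-3,4,6-trimethylphenyl)ethyl]-2-methyloxirane | C1[C@](O1)(C)CCc2c(C)c(OC)c(C)c(C)c2OC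
F6 | step 16 | (2R)-8a-methoxy-2,5,7,8-tetramethyl-2-[(4R,8S)-4,8,12-trimethyltridec-12-en-1-yl]-2,3,4,8a-tetrahydro-6H-chromen-6-one (C8a epimers) | C=C(C)CCC[C@@H](C)CCC[C@@H](C)CCC[C@]1(C)CCC2=C(C)C(=O)C(C)=C(C)C2(OC)O1
F7 | step 9 | [(2S)-3-bromo-2-methylpropoxy](tert-butyl)dimethylsilane | BrC[C@@H](C)CO[Si](C)(C)C(C)(C)C
F8 | step 9 | {(2S)-3-[tert-butyl(dimethyl)silyl]oxy-2-methylpropyl}magnesium bromide | Br[Mg]C[C@@H](C)CO[Si](C)(C)C(C)(C)C
F9 | step 9 | tert-butyl{[(2R)-2,6-dimethylhept-6-en-1-yl]oxy}dimethylsilane | C=C(C)CCC[C@@H](C)CO[Si](C)(C)C(C)(C)C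
F10 | step 9 | (2R)-2,6-dimethylhept-6-en-1-ol | C=C(C)CCC[C@@H](C)CO
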